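**Retrosynthetic overview**
1. Target (2S,4R, 2,4-trans) ⇐ methanolysis of its 4-nitrobenzoate ⇐ Mitsunobu inversion of the 2,4-cis alcohol ⇐ hydride reduction of (2S)-5,7-dimethoxy-8-prenylflavanone, so C4 is controlled by C2.
2. Pyranone ring (O1–C2) ⇐ intramolecular Mitsunobu etherification with inversion of an o-hydroxyaryl β-hydroxy ketone; C2 comes from purchased (R)-3-hydroxy-3-phenylpropanoic acid.
3. C4–C4a bond ⇐ photo-Fries 1,3-acyl shift of the aryl ester of that acid.
4. Aryl ester ⇐ 2-prenyl-3,5-dimethoxyphenol ⇐ 3,5-dimethoxyphenol + prenyl bromide.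
5. Ring order: the A ring and the phenyl ring are purchased; the heterocyclic ring is the only ring formed (step 4).

Assumption: (R)-3-hydroxy-3-phenylpropanoic acid is bought as the enantiopure building block.

**Route**

Step 1
Reactants: 1 3,5-dimethoxyphenol; 2 prenyl bromide
Product: 3 3,5-dimethoxy-2-(3-methylbut-2-en-1-yl)phenol
Conditions: NaH (1.05 equiv), toluene, 0 °C → rt; then 2 (1.0 equiv), rt
Reagents that add atoms: none other than reactant 2 (prenyl bromide, CC(C)=CCBr)
Why: ortho C-alkylation of the tight sodium phenoxide ion pair in a non-polar solvent (phenoxide C-prenylation); the two ortho sites of 1 are equivalent, and the O-prenyl and 4-prenyl by-products are removed by chromatography.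

Step 2
Reactants: 3; 4 (R)-3-hydroxy-3-phenylpropanoic acid
Product: 5 3,5-dimethoxy-2-(3-methylbut-2-en-1-yl)phenyl (3R)-3-hydroxy-3-phenylpropanoate
Conditions: EDC·HCl, DMAP (0.1 equiv), CH2Cl2, 0 °C → rt, slow addition of 4
Reagents that add atoms: none other than reactant 4
Why: Steglich esterification, in which the phenol captures the acyl-pyridinium faster than the hindered secondary benzylic hydroxyl; the carbinol stereocentre is not involved and the acid-sensitive o-prenylphenol sees no strong acid.

Step 3
Reactants: 5
Product: 6 (3R)-3-hydroxy-1-[2-hydroxy-4,6-dimethoxy-3-(3-methylbut-2-en-1-yl)phenyl]-3-phenylpropan-1-one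
Conditions: hν (254 nm, quartz flow reactor), degassed MeCN (0.01 M), 20 °C, run to about 70% conversion and recycle 5
Reagents that add atoms: none
Why: Proposed new method: photo-Fries rearrangement of an aryl ester carrying a free, enantiopure β-hydroxy-β-phenyl stereocentre and an o-prenyl group, where excitation of the electron-rich aryl ester homolyses the ArO–C(O) bond, the caged phenoxyl/acyl radical pair recombines at the only free ortho carbon faster than the primary acyl radical can decarbonylate or escape, and tautomerisation gives the hydrogen-bonded o-hydroxyaryl ketone, which is photostable through excited-state proton transfer; the carbinol carbon is never a radical or ionic site so its (R) configuration is carried through; the closest known reaction is the photo-Fries rearrangement of aryl cinnamates to 2'-hydroxychalcones.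

Step 4
Reactants: 6
Product: 7 (2S)-5,7-dimethoxy-8-(3-methylbut-2-en-1-yl)-2-phenylchroman-4-one
Conditions: PPh3, DIAD, THF (0.02 M), 0 °C → rt
Reagents that add atoms: none
Why: intramolecular Mitsunobu etherification, a 6-exo-tet SN2 attack of the phenol on the alkoxyphosphonium, closes the pyranone ring and inverts the purchased (R)-carbinol to C2-(S); the neutral conditions limit β-elimination to the chalcone.

Step 5
Reactants: 7
Product: 8 (2S,4S)-5,7-dimethoxy-8-(3-methylbut-2-en-1-yl)-2-phenylchroman-4-ol (2,4-cis)
Conditions: NaBH4, THF–MeOH (1:1), 0 °C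
Reagents that add atoms: none
Why: substrate-controlled ketone reduction in which hydride adds axially to the half-chair with the 2-phenyl equatorial, giving the 2,4-cis alcohol (4S); the cold, short reaction avoids base-induced ring opening at C2, and the prenyl alkene is inert.

Step 6
Reactants: 8; 9 4-nitrobenzoic acid
Product: 10 (2S,4R)-5,7-dimethoxy-8-(3-methylbut-2-en-1-yl)-2-phenylchroman-4-yl 4-nitrobenzoate (2,4-trans)
Conditions: PPh3, DIAD, 9 (1.5 equiv), THF, 0 °C → rt; short silica plug
Reagents that add atoms: none other than reactant 9 (4-nitrobenzoic acid, O=C(O)c1ccc(cc1)[N+](=O)[O-]), which supplies the 4-nitrobenzoyl group and the new C4 oxygen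
Why: Mitsunobu inversion in which the carboxylate displaces the alkoxyphosphonium from the face opposite the departing oxygen, turning 4S into 4R; if the electron-rich benzylic centre reacts through an ion pair, axial capture should still favour the 2,4-trans ester, and C2 is not involved.

Step 7
Reactants: 10
Product: 11 (2S,4R)-5,7-dimethoxy-8-(3-methylbut-2-en-1-yl)-2-phenylchroman-4-ol (2,4-trans)
Conditions: K2CO3, MeOH–THF (3:1), rt
Reagents that add atoms: none
Why: base-mediated transesterification (methanolysis) cleaves the activated 4-nitrobenzoate at the acyl carbon, so the C4–O bond and both stereocentres are untouched and the prenyl alkene and aryl ethers are inert.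

**Compound list**
1 | 3,5-dimethoxyphenol | COc1cc(O)cc(OC)c1 | starting material
2 | prenyl bromide (1-bromo-3-methylbut-2-ene) | CC(C)=CCBr | starting material
3 | 3,5-dimethoxy-2-(3-methylbut-2-en-1-yl)phenol | COc1cc(OC)c(CC=C(C)C)c(O)c1 | intermediate
4 | (R)-3-hydroxy-3-phenylpropanoic acid | OC(=O)C[C@@H](O)c1ccccc1 | starting material
5 | 3,5-dimethoxy-2-(3-methylbut-2-en-1-yl)phenyl (3R)-3-hydroxy-3-phenylpropanoate | COc1cc(OC)c(CC=C(C)C)c(OC(=O)C[C@@H](O)c2ccccc2)c1 | intermediate
6 | (3R)-3-hydroxy-1-[2-hydroxy-4,6-dimethoxy-3-(3-methylbut-2-en-1-yl)phenyl]-3-phenylpropan-1-one | COc1cc(OC)c(C(=O)C[C@@H](O)c2ccccc2)c(O)c1CC=C(C)C | intermediate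
7 | (2S)-5,7-dimethoxy-8-(3-methylbut-2-en-1-yl)-2-phenylchroman-4-one | COc1cc(OC)c2c(c1CC=C(C)C)O[C@H](c1ccccc1)CC2=O | intermediate
8 | (2S,4S)-5,7-dimethoxy-8-(3-methylbut-2-en-1-yl)-2-phenylchroman-4-ol (cis) | COc1cc(OC)c2c(c1CC=C(C)C)O[C@H](c1ccccc1)C[C@@H]2O | intermediate
9 | 4-nitrobenzoic acid | O=C(O)c1ccc(cc1)[N+](=O)[O-] | starting material
10 | (2S,4R)-5,7-dimethoxy-8-(3-methylbut-2-en-1-yl)-2-phenylchroman-4-yl 4-nitrobenzoate (trans) | COc1cc(OC)c2c(c1CC=C(C)C)O[C@H](c1ccccc1)C[C@H]2OC(=O)c1ccc(cc1)[N+](=O)[O-] | intermediate
11 | (2S,4R)-5,7-dimethoxy-8-(3-methylbut-2-en-1-yl)-2-phenylchroman-4-ol (trans) | COc1cc(OC)c2c(c1CC=C(C)C)O[C@H](c1ccccc1)C[C@H]2O | target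

**Totals**
Total steps: 7. Longest linear sequence: 7 (steps 1–7, from 1 to 11).

**Three steps most likely to fail**
1. Step 3, the proposed new photo-Fries step. Risks are para-acyl isomer formation, cage escape back to 3, and inner-filter slowdown by the product. Fallback (known chemistry, anionic C-acylation instead of a radical-pair shift): protect 3 as its MOM ether, ortho-lithiate between OMOM and OMe (n-BuLi, THF, 0 °C), acylate with the Weinreb amide of O-TBS-protected 4, then remove MOM and TBS under mild acid to give 6.
2. Step 4, the Mitsunobu ring closure. The risk is dehydration of the β-hydroxy ketone to the chalcone, which recloses to racemic 7. Fallback (bond order reversed): intermolecular Mitsunobu of 3 with ethyl (R)-3-hydroxy-3-phenylpropanoate to make the (S)-aryl ether first, saponify, then intramolecular Friedel–Crafts acylation (TFAA, 0 °C) to 7, so no β-hydroxy ketone is ever formed.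
3. Step 6, the C4 inversion. Risks are elimination to the flav-3-ene and partial SN1 scrambling at the very electron-rich benzylic centre. Fallback (ionisation and equilibration instead of SN2): ionise 8 in AcOH with catalytic PPTS to equilibrate through the stabilised C4 cation to the 4-axial (trans) acetate, then K2CO3/MeOH to 11.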